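Remark (assumption): the SMILES is taken literally, so the two 5/7 lactone cores are of opposite absolute configuration. Xanthane-type locants are used: north half C1–C15 (lactone ring A = C7, C8, O, C12, C11 with C13 exocyclic; ring B = C1, C5–C10; C14 = methyl on C10; C4/C15 = acetyl on C3), south half C1'–C15' (lactone ring D = C7', C8', O, C12', C11'; ring E = C1', C5'–C10'; chain C2'–C3'–C4'(=O)–C15' on C1'), ring C = C1, C2, C3, C11', C13', C5. The target is (1S,5S,7R,8R,10S,11'S,7'S,8'S,10'R).

## Structural features

- The target joins two xanthane-type lactones. The north half has an α-methylene γ-lactone (ring A) cis-fused at C7/C8 to cycloheptane ring B. The south half has a γ-lactone (ring D) cis-fused at C7'/C8' to cycloheptene ring E (C1'=C5'), which carries a 3-oxobutyl chain on C1'.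
- The halves meet in cyclohexene ring C, trans-fused to ring B at C1–C5 and spiro-fused to ring D at the quaternary C11'. C3 bears an acetyl group conjugated with C2=C3, and C1 is a tertiary allylic alcohol.
- On ring B the lactone bonds at C7 and C8, the C14 methyl, the C1 hydroxyl and the C5–C13' bond all lie on one face. C1, C5 and C10 are contiguous, as are C11', C7' and C8'.
- The two bicyclic cores are antipodal (7R,8R,10S against 7'S,8'S,10'R), so this is not a homochiral dimer.
- At the spiro centre, C13' sits on the convex face of lactone D (syn to H7' and H8') and C3 on the concave face (syn to C6'). C3 therefore occupies the face that a reagent approaching the lactone would avoid.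
- Fragile groups are the α-methylene lactone (Michael acceptor), the tertiary γ-hydroxy enone (dehydration, retro-aldol), two methyl ketones and a trisubstituted alkene.
- The real difficulty is ring C: a quaternary spiro centre of contra-steric configuration next to a tertiary carbinol, plus the need to supply both enantiomeric series of the 5/7 core.

## Logic of the disconnections

**29 to 27.** The C11=C13 double bond is cut back to a C13–NMe2 single bond. The methylene lactone is the most electrophilic group and would not survive enolate or Michael chemistry, so it travels as its amine adduct. The forward step must be a mild elimination that leaves the hydroxy enone alone.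

**27 to 25.** The C3–C4 bond is cut, giving an enol triflate at C3 and an acetyl anion equivalent. This turns the γ-hydroxy enone into the enol derivative of a β-hydroxy ketone (24, 23), which is an aldol retron. Enolization can only go toward C2 because C11' is quaternary; the tertiary hydroxyl must be masked (24).

**23 to 15 + 20 (key).** The bonds C11'–C13' and C1–C2 are cut. C13' is assigned to the north half as an exocyclic enone carbon, and C2/C3 to the south half as an acetyl group on the lactone α-carbon. Both bonds are then polarity-matched (β-keto lactone donor to enone; methyl ketone enolate to ring ketone). Because C3 is already on C11' when C13' arrives, the normal convex-face attack on the lactone gives the required spiro configuration. The step removes ring C, three stereocentres and the union of the halves at once. It demands a trans-fused ketol and no loss of the acetyl group.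

**20 to 19; 15 to 14 to 11 + 12 to 10.** In 20 the bonds C5–C13' and C11–C13 (both to CH2NMe2) are cut back to the bare keto lactone 19. In 15 the C11'–C3 bond is cut (lactone acylation), then the C1'–C2' bond (cross-coupling of triflate 11 with the borane from 12), then the triflate returns to ketone 10. Each forward step relies on the ketone reacting before the lactone and on enolization at the unsubstituted α-carbon.

**19 and 10 to 17 and 8.** These two keto lactones are enantiomers. Each loses C5 (one-carbon ring expansion), giving a cyclohexanone whose three stereocentres can come from an arene. The forward step must insert the carbon on the CH2 side of the ketone.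

**17 and 8 to 16/7 and 6 to 5.** Both enantiomers come from one racemate by kinetic resolution. Since the target needs both antipodes, neither is discarded.

**5 to 4 to 3 to 1 + 2.** The three ring stereocentres are cut back to a flat benzofuranone (all-cis hydrogenation), and that to methylhydroquinone and glyoxylic acid.

## Other disconnections considered

**Alternative 1:** Cut C5–C13' and C3–C11' (the biomimetic cut, and the first to come to mind). The forward step is a Diels–Alder reaction of the dienone of 8-epi-xanthatin A1 with the exocyclic methylene of the south monomer A2, giving the β,γ-unsaturated ketone A3, followed by γ-oxygenation of its dienolate at C1.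
- In A2 the open face of C11'=C13' is the convex one. A diene bonding there ends with C3 syn to H7', the opposite of the target, and a bimolecular cycloaddition offers no handle to reverse this.
- A1 carries its own methylene lactone and would also act as dienophile.
- The C1 hydroxyl, trans to H5, would still need separate steps.
The chosen plan uses the same convex-face bias productively.

**Alternative 2:** Cut C2–C3 and C11'–C13'. The forward step is a Diels–Alder reaction with the roles reversed: the alkylidene lactone A4 as dienophile and the bis-exocyclic diene A5 of the north half, giving A6.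
- C13' would arrive on the convex face, which is correct.
- A5 is a 2,3-dialkylbutadiene with almost no electronic bias, so both orientations are expected.
- A6 has a tetrasubstituted C1=C5 alkene and a saturated C2–C3 bond. Reaching the carbinol and enone would need a formal anti-Markovnikov hydration and a dehydrogenation after the key event.

**Alternative 3:** Cut C2=C3. The forward step is a ring-closing metathesis of diene A7 (vinyl carbinol at C1, 3-oxobut-1-en-2-yl group on C11').
- A7 already contains C1, C5 and C11', each of which must be made beforehand in separate alkylation and addition steps. The ring closure gives no stereochemical simplification.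
- The metathesis must form an acyl-substituted trisubstituted alkene between a quaternary carbon and a tertiary carbinol, in competition with the methylene lactone.
- The linear sequence is longer.

Key step: step 14

## Route

Step 1
Reactants: 1 2-methylbenzene-1,4-diol; 2 glyoxylic acid
Product: 3 rac-3,5-dihydroxy-6-methyl-1-benzofuran-2(3H)-one
Conditions: 2 (50% aq), NaOH, H2O, N2, 0 °C to rt; then aq HCl, 60 °C
Reagents that add atoms: none
Why: Electrophilic aromatic hydroxyalkylation of the phenoxide by the aldehyde at the free position ortho to O-4 and para to the methyl group, then acid-promoted lactonization of the mandelic acid onto that phenol; the carbinol centre is racemic and is removed in step 2, and any 7-methyl regioisomer is removed by crystallization.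

Step 2
Reactants: 3 rac-3,5-dihydroxy-6-methyl-1-benzofuran-2(3H)-one
Product: 4 5-hydroxy-6-methyl-1-benzofuran-2(3H)-one
Conditions: H2 (4 bar), Pd/C, AcOH, cat. H2SO4, 50 °C
Reagents that add atoms: none
Why: Hydrogenolysis of the benzylic, α-acyl C–O bond (mandelic acid to arylacetic acid reduction); the aryl lactone and the phenol are not reduced on palladium under these conditions.

Step 3
Reactants: 4 5-hydroxy-6-methyl-1-benzofuran-2(3H)-one
Product: 5 rac-(3aR*,5R*,6S*,7aR*)-5-hydroxy-6-methylhexahydro-1-benzofuran-2(3H)-one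
Conditions: H2 (60 bar), Rh/Al2O3, i-PrOH, 50 °C
Reagents that add atoms: none
Why: Heterogeneous arene hydrogenation delivers all six hydrogens to one face of the adsorbed ring, so the lactone bonds, the methyl group and the hydroxyl end up all-cis; this fixes the relative configuration of the future C7, C8 and C10 (racemic), and minor isomers are removed by crystallization.

Step 4
Reactants: 5 rac-(3aR*,5R*,6S*,7aR*)-5-hydroxy-6-methylhexahydro-1-benzofuran-2(3H)-one
Product: 6 (3aS,5S,6R,7aS)-5-hydroxy-6-methylhexahydro-1-benzofuran-2(3H)-one and 7 (3aR,5R,6S,7aR)-6-methyl-2-oxooctahydro-1-benzofuran-5-yl acetate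
Conditions: Burkholderia cepacia lipase, vinyl acetate, t-BuOMe, 30 °C, stopped near half conversion; chromatography
Reagents that add atoms: vinyl acetate, C=COC(C)=O
Why: Lipase-catalysed kinetic resolution by irreversible transacylation; by the empirical size rule for secondary alcohols the enantiomer with the (5R) carbinol (methyl-bearing carbon as the large group) should be acylated and the (5S) alcohol left, and both products are used (6 for the south half, 7 for the north half).

Step 5
Reactants: 6 (3aS,5S,6R,7aS)-5-hydroxy-6-methylhexahydro-1-benzofuran-2(3H)-one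
Product: 8 (3aS,6R,7aS)-6-methylhexahydro-1-benzofuran-2,5-dione
Conditions: (n-Pr4N)RuO4 (5 mol%), N-methylmorpholine N-oxide, 4 Å sieves, CH2Cl2, rt
Reagents that add atoms: none
Why: Ley–Griffith oxidation of the secondary alcohol under neutral conditions, which should leave the α-methyl stereocentre untouched.

Step 6
Reactants: 8 (3aS,6R,7aS)-6-methylhexahydro-1-benzofuran-2,5-dione
Product: 10 (3aS,7R,8aS)-7-methylhexahydro-2H-cyclohepta[b]furan-2,6(3H)-dione, via α-silyl ketone 9 (not isolated)
Conditions: Me3SiCHN2, BF3·OEt2, CH2Cl2, −78 to −30 °C; then 1 M HCl, THF, rt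
Reagents that add atoms: (trimethylsilyl)diazomethane, C[Si](C)(C)C=[N+]=[N-]
Why: Lewis-acid-promoted diazoalkane homologation (Tiffeneau–Demjanov-type ring expansion): addition to the ketone, 1,2-shift of the less substituted α-carbon (CH2 rather than CHMe) with loss of N2, then protodesilylation; the lactone carbonyl is inert and the cycloheptanone formed is less reactive than the cyclohexanone, which limits over-homologation.

Step 7
Reactants: 10 (3aS,7R,8aS)-7-methylhexahydro-2H-cyclohepta[b]furan-2,6(3H)-dione
Product: 11 (3aS,7R,8aS)-7-methyl-2-oxo-3,3a,4,7,8,8a-hexahydro-2H-cyclohepta[b]furan-6-yl trifluoromethanesulfonate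
Conditions: KN(SiMe3)2 (1.05 equiv), THF, −78 °C; then PhNTf2
Reagents that add atoms: N-phenylbis(trifluoromethanesulfonimide), O=S(=O)(N(c1ccccc1)S(=O)(=O)C(F)(F)F)C(F)(F)F
Why: Kinetic deprotonation of the ketone (more acidic than the lactone) at the unsubstituted α-carbon C5' and O-sulfonylation give the less substituted enol triflate, which places the future C1'=C5' double bond; C10' is not touched.

Step 8
Reactants: 11 (3aS,7R,8aS)-7-methyl-2-oxo-3,3a,4,7,8,8a-hexahydro-2H-cyclohepta[b]furan-6-yl trifluoromethanesulfonate; 12 2-methyl-2-vinyl-1,3-dioxolane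
Product: 14 (3aS,7R,8aS)-7-methyl-6-[2-(2-methyl-1,3-dioxolan-2-yl)ethyl]-3,3a,4,7,8,8a-hexahydro-2H-cyclohepta[b]furan-2-one, via B-alkyl-9-BBN borane 13 (not isolated)
Conditions: 12, 9-borabicyclo[3.3.1]nonane (0.5 M in THF), 0 °C to rt; then 11, PdCl2(dppf) (dppf = 1,1'-bis(diphenylphosphino)ferrocene, 5 mol%), K3PO4 (3 M aq), THF/DMF, 50 °C
Reagents that add atoms: none
Why: Anti-Markovnikov hydroboration of the vinyl group followed by B-alkyl Suzuki–Miyaura coupling with the enol triflate installs the ketal-protected 3-oxobutyl chain on C1' with the C1'=C5' alkene in place.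

Step 9
Reactants: 14 (3aS,7R,8aS)-7-methyl-6-[2-(2-methyl-1,3-dioxolan-2-yl)ethyl]-3,3a,4,7,8,8a-hexahydro-2H-cyclohepta[b]furan-2-one
Product: 15 (3R,3aS,7R,8aS)-3-acetyl-7-methyl-6-[2-(2-methyl-1,3-dioxolan-2-yl)ethyl]-3,3a,4,7,8,8a-hexahydro-2H-cyclohepta[b]furan-2-one
Conditions: LiN(SiMe3)2 (2.2 equiv), THF, −78 °C; 1-acetylimidazole, −78 to 0 °C; aq NH4Cl
Reagents that add atoms: 1-acetylimidazole, CC(=O)n1ccnc1
Why: Claisen-type C-acylation of the lactone enolate (the only acidic C–H in 14) with an acyl imidazole; the second equivalent of base takes up the more acidic β-keto lactone, whose C11' centre is labile and drawn as the trans epimer.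

Step 10
Reactants: 7 (3aR,5R,6S,7aR)-6-methyl-2-oxooctahydro-1-benzofuran-5-yl acetate
Product: 16 (3aR,5R,6S,7aR)-5-hydroxy-6-methylhexahydro-1-benzofuran-2(3H)-one
Conditions: K2CO3 (0.2 equiv), MeOH, rt; then aq HCl to pH 2
Reagents that add atoms: none
Why: Base-catalysed transesterification removes the acetate; any ring-opened hydroxy ester recloses to the cis-fused γ-lactone on acidification, and no stereocentre is affected.

Step 11
Reactants: 16 (3aR,5R,6S,7aR)-5-hydroxy-6-methylhexahydro-1-benzofuran-2(3H)-one
Product: 17 (3aR,6S,7aR)-6-methylhexahydro-1-benzofuran-2,5-dione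
Conditions: (n-Pr4N)RuO4 (5 mol%), N-methylmorpholine N-oxide, 4 Å sieves, CH2Cl2, rt
Reagents that add atoms: none
Why: Ley–Griffith oxidation as in step 5, on the enantiomer.

Step 12
Reactants: 17 (3aR,6S,7aR)-6-methylhexahydro-1-benzofuran-2,5-dione
Product: 19 (3aR,7S,8aR)-7-methylhexahydro-2H-cyclohepta[b]furan-2,6(3H)-dione, via α-silyl ketone 18 (not isolated)
Conditions: Me3SiCHN2, BF3·OEt2, CH2Cl2, −78 to −30 °C; then 1 M HCl, THF, rt
Reagents that add atoms: (trimethylsilyl)diazomethane, C[Si](C)(C)C=[N+]=[N-]
Why: The same diazoalkane ring expansion as in step 6 on the enantiomer, with migration of the CH2 carbon and protodesilylation.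

Step 13
Reactants: 19 (3aR,7S,8aR)-7-methylhexahydro-2H-cyclohepta[b]furan-2,6(3H)-dione
Product: 20 (3S,3aR,5S,7S,8aR)-3,5-bis[(dimethylamino)methyl]-7-methylhexahydro-2H-cyclohepta[b]furan-2,6(3H)-dione
Conditions: LiN(i-Pr)2 (2.3 equiv), THF, −78 °C; CH2=NMe2+ I− (3 equiv), −78 °C to rt; used crude
Reagents that add atoms: N,N-dimethylmethyleneiminium iodide, C[N+](C)=C.[I-]
Why: Double Mannich aminomethylation of the bis-enolate (kinetic ketone enolate at the unsubstituted C5 plus the lactone enolate at C11); the lactone is attacked on its convex face, and the configuration at C5 and C11 is immaterial because both centres become trigonal later.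

Step 14
Reactants: 15 (3R,3aS,7R,8aS)-3-acetyl-7-methyl-6-[2-(2-methyl-1,3-dioxolan-2-yl)ethyl]-3,3a,4,7,8,8a-hexahydro-2H-cyclohepta[b]furan-2-one; 20 (3S,3aR,5S,7S,8aR)-3,5-bis[(dimethylamino)methyl]-7-methylhexahydro-2H-cyclohepta[b]furan-2,6(3H)-dione
Product: 23 β-ketol (1S,5S,7R,8R,10S,11S,7'S,8'S,10'R,11'S) with ring C closed (C1–OH, C3=O), C13–NMe2 and C4' as ethylene ketal, via exocyclic enone 21 (not isolated), via Michael adduct 22 (not isolated)
Conditions: MeCN, 60 °C; then DBU (1.5 equiv), rt to 40 °C
Reagents that add atoms: none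
Why: This is a Robinson annulation in its Mannich-base form, stopped at the β-ketol (Michael addition, then intramolecular aldol addition). On warming, the β-amino ketone of 20 loses Me2NH by E1cB through the C1 enol(ate) to give enone 21, while the β-amino lactone, whose α-hydrogen is far less acidic, keeps its amine. The enolate of β-keto lactone 15 adds through C11' to the unhindered exocyclic C13'; it is attacked on the convex face of the cis-fused bicycle (the face of H7' and H8', away from ring E), which places C13' syn to H7' and pushes the acetyl group to the concave face, i.e. 11'S as in the target. DBU then enolizes the acetyl methyl group (C2) and closes ring C by a 6-(enolexo)-exo-trig aldol addition to the C1 ketone. In the chair transition state the quaternary C11' forces the C5–C6 bond equatorial, the larger C10 branch takes the second equatorial site and the carbonyl oxygen becomes axial, so the B/C fusion is trans; C2 enters C1 anti to the C14 methyl group, giving the 1S carbinol with OH cis to that methyl. C5 is α to the C1 ketone in 22 and equilibrates under DBU, so the adduct should drain through the epimer (5S, C13' cis to C14) that fits this transition state. The selectivities needed are ketone-over-lactone elimination (secured by the acidity difference), C- over O-alkylation of the β-keto lactone, and fused over bridged aldol closure (the alternative enolate at C10 is tertiary and would give a strained bridgehead ketone).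

Step 15
Reactants: 23 β-ketol (1S,5S,7R,8R,10S,11S,7'S,8'S,10'R,11'S)
Product: 24 C1 trimethylsilyl ether of 23
Conditions: 1-(trimethylsilyl)imidazole, CH2Cl2, 40 °C
Reagents that add atoms: 1-(trimethylsilyl)imidazole, C[Si](C)(C)n1ccnc1
Why: Silylation of the tertiary alcohol with a reagent that does not enolize ketones; it prevents alkoxide formation (retro-aldol) in the next step.

Step 16
Reactants: 24 C1 trimethylsilyl ether of 23
Product: 25 enol triflate (C2=C3–OSO2CF3) of 24
Conditions: KN(SiMe3)2 (1.2 equiv), THF, −78 °C; N-(5-chloropyridin-2-yl)bis(trifluoromethanesulfonimide), −78 to −20 °C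
Reagents that add atoms: N-(5-chloropyridin-2-yl)bis(trifluoromethanesulfonimide), O=S(=O)(N(c1ccc(Cl)cn1)S(=O)(=O)C(F)(F)F)C(F)(F)F
Why: The C3 ketone can enolize only toward C2 because C11' is quaternary, and it is more acidic than the remaining lactone C–H; low-temperature trapping of the potassium enolate outruns β-elimination of the silyloxy group.

Step 17
Reactants: 25 enol triflate (C2=C3–OSO2CF3) of 24
Product: 27 amino enone (target skeleton with (11S)-C11H–CH2NMe2 in place of C11=C13H2), via 2-ethoxydiene 26 (not isolated)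
Conditions: tributyl(1-ethoxyvinyl)stannane, Pd(PPh3)4 (10 mol%), CuI (20 mol%), LiCl (3 equiv), DMF, 70 °C; then 2 M HCl, THF, rt; NaHCO3 work-up
Reagents that add atoms: tributyl(1-ethoxyvinyl)stannane, CCOC(=C)[Sn](CCCC)(CCCC)CCCC; water, O
Why: Stille coupling (oxidative addition of zerovalent palladium to the enol triflate, copper-assisted transmetalation) attaches an acetyl anion equivalent at C3; aqueous acid then hydrolyses the enol ether to the conjugated methyl ketone, the dioxolane to the C4' ketone and the silyl ether to the C1 alcohol, whose ionization is disfavoured by the electron-poor enone.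

Step 18
Reactants: 27 amino enone (target skeleton with (11S)-C11H–CH2NMe2)
Product: 29 target CNP0195550.1, via trimethylammonium iodide 28 (not isolated)
Conditions: MeI (excess), THF, rt; then aq NaHCO3, EtOAc, rt
Reagents that add atoms: none
Why: N-Methylation turns the amine into a leaving group and mild base induces E1cB (Hofmann-type) elimination of trimethylamine from the lactone, regenerating the α-methylene lactone without touching the ketones, the tertiary alcohol or any stereocentre.

## Compound list

1 | 2-methylbenzene-1,4-diol (methylhydroquinone) | Cc1cc(O)ccc1O | starting material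
2 | glyoxylic acid (used as 50% aqueous solution) | O=CC(=O)O | starting material
3 | rac-3,5-dihydroxy-6-methyl-1-benzofuran-2(3H)-one | OC1C(=O)Oc2cc(C)c(O)cc12 | intermediate
4 | 5-hydroxy-6-methyl-1-benzofuran-2(3H)-one | O=C1Cc2cc(O)c(C)cc2O1 | intermediate
5 | rac-(3aR*,5R*,6S*,7aR*)-5-hydroxy-6-methylhexahydro-1-benzofuran-2(3H)-one (all-cis; racemate, one enantiomer drawn) | C1C(=O)O[C@@H]2C[C@H](C)[C@H](O)C[C@H]12 | intermediate
6 | (3aS,5S,6R,7aS)-5-hydroxy-6-methylhexahydro-1-benzofuran-2(3H)-one | C1C(=O)O[C@H]2C[C@@H](C)[C@@H](O)C[C@@H]12 | intermediate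
7 | (3aR,5R,6S,7aR)-6-methyl-2-oxooctahydro-1-benzofuran-5-yl acetate | C1C(=O)O[C@@H]2C[C@H](C)[C@H](OC(C)=O)C[C@H]12 | intermediate
8 | (3aS,6R,7aS)-6-methylhexahydro-1-benzofuran-2,5-dione | C1C(=O)O[C@H]2C[C@@H](C)C(=O)C[C@@H]12 | intermediate
9 | (3aR,7R,8aS)-7-methyl-5-(trimethylsilyl)hexahydro-2H-cyclohepta[b]furan-2,6(3H)-dione (both C5 epimers) | C1C(=O)O[C@H]2C[C@@H](C)C(=O)C([Si](C)(C)C)C[C@@H]12 | intermediate (not isolated)
10 | (3aS,7R,8aS)-7-methylhexahydro-2H-cyclohepta[b]furan-2,6(3H)-dione | C1C(=O)O[C@H]2C[C@@H](C)C(=O)CC[C@@H]12 | intermediate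
11 | (3aS,7R,8aS)-7-methyl-2-oxo-3,3a,4,7,8,8a-hexahydro-2H-cyclohepta[b]furan-6-yl trifluoromethanesulfonate | C1C(=O)O[C@H]2C[C@@H](C)C(OS(=O)(=O)C(F)(F)F)=CC[C@@H]12 | intermediate
12 | 2-methyl-2-vinyl-1,3-dioxolane | C=CC1(C)OCCO1 | starting material
13 | 9-[2-(2-methyl-1,3-dioxolan-2-yl)ethyl]-9-borabicyclo[3.3.1]nonane | CC1(CCB2C3CCCC2CCC3)OCCO1 | intermediate (not isolated)
14 | (3aS,7R,8aS)-7-methyl-6-[2-(2-methyl-1,3-dioxolan-2-yl)ethyl]-3,3a,4,7,8,8a-hexahydro-2H-cyclohepta[b]furan-2-one | C1C(=O)O[C@H]2C[C@@H](C)C(CCC3(C)OCCO3)=CC[C@@H]12 | intermediate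
15 | (3R,3aS,7R,8aS)-3-acetyl-7-methyl-6-[2-(2-methyl-1,3-dioxolan-2-yl)ethyl]-3,3a,4,7,8,8a-hexahydro-2H-cyclohepta[b]furan-2-one (C3 labile, keto form) | CC(=O)[C@@H]1C(=O)O[C@H]2C[C@@H](C)C(CCC3(C)OCCO3)=CC[C@@H]12 | intermediate
16 | (3aR,5R,6S,7aR)-5-hydroxy-6-methylhexahydro-1-benzofuran-2(3H)-one | C1C(=O)O[C@@H]2C[C@H](C)[C@H](O)C[C@H]12 | intermediate
17 | (3aR,6S,7aR)-6-methylhexahydro-1-benzofuran-2,5-dione | C1C(=O)O[C@@H]2C[C@H](C)C(=O)C[C@H]12 | intermediate
18 | (3aS,7S,8aR)-7-methyl-5-(trimethylsilyl)hexahydro-2H-cyclohepta[b]furan-2,6(3H)-dione (both C5 epimers) | C1C(=O)O[C@@H]2C[C@H](C)C(=O)C([Si](C)(C)C)C[C@H]12 | intermediate (not isolated)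
19 | (3aR,7S,8aR)-7-methylhexahydro-2H-cyclohepta[b]furan-2,6(3H)-dione | C1C(=O)O[C@@H]2C[C@H](C)C(=O)CC[C@H]12 | intermediate
20 | (3S,3aR,5S,7S,8aR)-3,5-bis[(dimethylamino)methyl]-7-methylhexahydro-2H-cyclohepta[b]furan-2,6(3H)-dione | CN(C)C[C@H]1C(=O)O[C@@H]2C[C@H](C)C(=O)[C@H](CN(C)C)C[C@H]12 | intermediate
21 | (3S,3aR,7S,8aR)-3-[(dimethylamino)methyl]-7-methyl-5-methylidenehexahydro-2H-cyclohepta[b]furan-2,6(3H)-dione | CN(C)C[C@H]1C(=O)O[C@@H]2C[C@H](C)C(=O)C(=C)C[C@H]12 | intermediate (not isolated)
22 | Michael adduct (5S,7R,8R,10S,11S,7'S,8'S,10'R,11'S): north keto lactone (C1=O, C13–NMe2) linked by C5–C13'H2–C11' to the 11'-acetyl south lactone (C4' ethylene ketal) | CN(C)C[C@H]1C(=O)O[C@@H]2C[C@H](C)C(=O)[C@H](C[C@]3(C(C)=O)C(=O)O[C@H]4C[C@@H](C)C(CCC5(C)OCCO5)=CC[C@@H]34)C[C@H]12 | intermediate (not isolated)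
23 | β-ketol (1S,5S,7R,8R,10S,11S,7'S,8'S,10'R,11'S): ring C closed, C1–OH, C3=O, C13–NMe2, C4' ethylene ketal | CN(C)C[C@H]1C(=O)O[C@@H]2C[C@H](C)[C@@]3(O)CC(=O)[C@@]4(C[C@@H]3C[C@H]12)C(=O)O[C@H]1C[C@@H](C)C(CCC5(C)OCCO5)=CC[C@H]14 | intermediate
24 | C1 trimethylsilyl ether of 23 | CN(C)C[C@H]1C(=O)O[C@@H]2C[C@H](C)[C@@]3(O[Si](C)(C)C)CC(=O)[C@@]4(C[C@@H]3C[C@H]12)C(=O)O[C@H]1C[C@@H](C)C(CCC5(C)OCCO5)=CC[C@H]14 | intermediate
25 | enol triflate of 24 (C2=C3–OSO2CF3) | CN(C)C[C@H]1C(=O)O[C@@H]2C[C@H](C)[C@@]3(O[Si](C)(C)C)C=C(OS(=O)(=O)C(F)(F)F)[C@@]4(C[C@@H]3C[C@H]12)C(=O)O[C@H]1C[C@@H](C)C(CCC5(C)OCCO5)=CC[C@H]14 | intermediate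
26 | 2-ethoxydiene (C3–C(OEt)=CH2; C1–OSiMe3; C4' ketal; C13–NMe2) | CN(C)C[C@H]1C(=O)O[C@@H]2C[C@H](C)[C@@]3(O[Si](C)(C)C)C=C(C(=C)OCC)[C@@]4(C[C@@H]3C[C@H]12)C(=O)O[C@H]1C[C@@H](C)C(CCC5(C)OCCO5)=CC[C@H]14 | intermediate (not isolated)
27 | amino enone: target skeleton with (11S)-C11H–CH2NMe2 in place of C11=C13H2 | CN(C)C[C@H]1C(=O)O[C@@H]2C[C@H](C)[C@@]3(O)C=C(C(C)=O)[C@@]4(C[C@@H]3C[C@H]12)C(=O)O[C@H]1C[C@@H](C)C(CCC(C)=O)=CC[C@H]14 | intermediate
28 | trimethylammonium iodide of 27 | C[N+](C)(C)C[C@H]1C(=O)O[C@@H]2C[C@H](C)[C@@]3(O)C=C(C(C)=O)[C@@]4(C[C@@H]3C[C@H]12)C(=O)O[C@H]1C[C@@H](C)C(CCC(C)=O)=CC[C@H]14.[I-] | intermediate (not isolated)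
29 | CNP0195550.1, (1S,5S,7R,8R,10S,11'S,7'S,8'S,10'R) | C=C1C(=O)O[C@@H]2C[C@H](C)[C@@]3(O)C=C(C(C)=O)[C@@]4(C[C@@H]3C[C@H]12)C(=O)O[C@H]1C[C@@H](C)C(CCC(C)=O)=CC[C@H]14 | target

## Step count and least certain steps

Total step count: 18. Longest linear sequence: 14 steps (steps 1–9, then 14–18).

**Step 14 (key step).** Three things can go wrong. The liberated dimethylamine can cleave the acetyl group from the non-enolizable β-keto lactone of 22 (retro-Claisen). The stereochemical funnelling at C5 and C1 can be incomplete, giving a cis-fused or bridged ketol. Equilibrating base can epimerize C10. The fallback sets out from 15 and 20 and separates the two bond formations. The Michael adduct 22 is isolated after the base-free thermal addition (MeCN, 60 °C, no DBU). Its acetyl group is converted with KN(SiMe3)2 and Me3SiCl at −78 °C into the kinetic trimethylsilyl enol ether F1. Ring C is then closed by an intramolecular Mukaiyama aldol addition (BF3·OEt2, CH2Cl2, −78 °C), which is irreversible, uses a regiodefined nucleophile and does not enolize C10. The route is rejoined at 23.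

**Step 6.** The methyl-bearing α-carbon may migrate in competition with the CH2 carbon, giving the regioisomeric cycloheptanone, and a second homologation is possible. The fallback sets out from 8 and fixes the regiochemistry through a cyclopropane that is then opened with release of strain. Kinetic enolization (LiN(i-Pr)2, Me3SiCl, −78 °C) gives the trimethylsilyl enol ether F2. Simmons–Smith cyclopropanation (Et2Zn, CH2I2) gives the siloxycyclopropane F3. FeCl3 in DMF cleaves the ring-fusion bond to the β-chloro ketone F4, and NaOAc in MeOH gives the cycloheptenone F5. Hydrogenation (H2, Pd/C, EtOAc) returns to 10.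

**Step 12.** The risk is the same as in step 6, in the enantiomeric series. The fallback sets out from 17 and runs through the trimethylsilyl enol ether F6, the siloxycyclopropane F7, the β-chloro ketone F8 and the cycloheptenone F9 under the same conditions. Hydrogenation returns to 19.

**Step 4.** The enzyme may discriminate poorly between the enantiomers of a cis-2-methylcyclohexanol whose hydroxyl is flanked by the methyl group, which would leave both series enantio-impure. (If the enzyme preferred the other enantiomer, the alcohol and acetate would simply exchange roles.) The fallback sets out from 5. It is oxidized as in step 5 to the racemic ketone, and the enantiomers are separated by preparative chromatography on a chiral stationary phase (supercritical CO2/MeOH). This gives 8 and 17 directly and makes step 10 unnecessary.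

**Step 17.** Oxidative addition and transmetalation may be slow at a triflate flanked by two fully substituted carbons, allowing triflate hydrolysis back to the ketone or protodestannylation of the reagent. The fallback sets out from 25 and replaces transmetalation by olefin insertion. A regioselective Heck reaction with butyl vinyl ether (Pd(OAc)2, 1,3-bis(diphenylphosphino)propane, Et3N, DMF, 80 °C) gives the 2-butoxydiene F10. The same acid hydrolysis (2 M HCl, THF) then returns to 27.

## Further compounds

F1 | step 14 | trimethylsilyl enol ether of the acetyl group of 22 (C3(OSiMe3)=C2H2) | CN(C)C[C@H]1C(=O)O[C@@H]2C[C@H](C)C(=O)[C@H](C[C@]3(C(=C)O[Si](C)(C)C)C(=O)O[C@H]4C[C@@H](C)C(CCC5(C)OCCO5)=CC[C@@H]34)C[C@H]12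
F2 | step 6 | (3aR,6R,7aS)-6-methyl-5-[(trimethylsilyl)oxy]-3a,6,7,7a-tetrahydro-1-benzofuran-2(3H)-one | C1C(=O)O[C@H]2C[C@@H](C)C(O[Si](C)(C)C)=C[C@@H]12
F3 | step 6 | siloxycyclopropane from F2 (CH2 added across C4=C5 on the face opposite the lactone) | C1C(=O)O[C@H]2C[C@@H](C)[C@]3(O[Si](C)(C)C)C[C@@H]3[C@@H]12
F4 | step 6 | (3aS,7R,8aS)-4-chloro-7-methylhexahydro-2H-cyclohepta[b]furan-2,6(3H)-dione (both C4 epimers) | C1C(=O)O[C@H]2C[C@@H](C)C(=O)CC(Cl)[C@@H]12
F5 | step 6 | (3aR,7R,8aS)-7-methyl-3,3a,8,8a-tetrahydro-2H-cyclohepta[b]furan-2,6(7H)-dione | C1C(=O)O[C@H]2C[C@@H](C)C(=O)C=C[C@@H]12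
F6 | step 12 | (3aS,6S,7aR)-6-methyl-5-[(trimethylsilyl)oxy]-3a,6,7,7a-tetrahydro-1-benzofuran-2(3H)-one | C1C(=O)O[C@@H]2C[C@H](C)C(O[Si](C)(C)C)=C[C@H]12
F7 | step 12 | siloxycyclopropane from F6 (enantiomer of F3) | C1C(=O)O[C@@H]2C[C@H](C)[C@@]3(O[Si](C)(C)C)C[C@H]3[C@H]12
F8 | step 12 | (3aR,7S,8aR)-4-chloro-7-methylhexahydro-2H-cyclohepta[b]furan-2,6(3H)-dione (both C4 epimers) | C1C(=O)O[C@@H]2C[C@H](C)C(=O)CC(Cl)[C@H]12
F9 | step 12 | (3aS,7S,8aR)-7-methyl-3,3a,8,8a-tetrahydro-2H-cyclohepta[b]furan-2,6(7H)-dione | C1C(=O)O[C@@H]2C[C@H](C)C(=O)C=C[C@H]12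
F0 | step 4 | none | none
F10 | step 17 | 2-butoxydiene (as 26 with OBu in place of OEt) | CN(C)C[C@H]1C(=O)O[C@@H]2C[C@H](C)[C@@]3(O[Si](C)(C)C)C=C(C(=C)OCCCC)[C@@]4(C[C@@H]3C[C@H]12)C(=O)O[C@H]1C[C@@H](C)C(CCC5(C)OCCO5)=CC[C@H]14
A1 | alternative 1 | 8-epi-xanthatin, (3aR,7S,8aR)-7-methyl-3-methylidene-6-[(1E)-3-oxobut-1-en-1-yl]-3,3a,4,7,8,8a-hexahydro-2H-cyclohepta[b]furan-2-one | C=C1C(=O)O[C@@H]2C[C@H](C)C(/C=C/C(C)=O)=CC[C@H]12
A2 | alternative 1 | (3aS,7R,8aS)-7-methyl-3-methylidene-6-(3-oxobutyl)-3,3a,4,7,8,8a-hexahydro-2H-cyclohepta[b]furan-2-one | C=C1C(=O)O[C@H]2C[C@@H](C)C(CCC(C)=O)=CC[C@@H]12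
A3 | alternative 1 | Diels–Alder adduct with C1=C2 and H at C3 (β,γ-unsaturated ketone having the target configuration at C5 and C11') | C=C1C(=O)O[C@@H]2C[C@H](C)C3=C[C@H](C(C)=O)[C@@]4(C[C@@H]3C[C@H]12)C(=O)O[C@H]1C[C@@H](C)C(CCC(C)=O)=CC[C@H]14
A4 | alternative 2 | (3E,3aS,7R,8aS)-7-methyl-6-(3-oxobutyl)-3-(2-oxopropylidene)-3,3a,4,7,8,8a-hexahydro-2H-cyclohepta[b]furan-2-one | CC(=O)/C=C1/C(=O)O[C@H]2C[C@@H](C)C(CCC(C)=O)=CC[C@@H]12
A5 | alternative 2 | (3aR,7S,8aR)-7-methyl-3,5,6-trimethylidenehexahydro-2H-cyclohepta[b]furan-2-one | C=C1C(=O)O[C@@H]2C[C@H](C)C(=C)C(=C)C[C@H]12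
A6 | alternative 2 | reversed-role adduct with C1=C5, C2H2 and H at C3 | C=C1C(=O)O[C@@H]2C[C@H](C)C3=C(C[C@H]12)C[C@@]4(C(=O)O[C@H]5C[C@@H](C)C(CCC(C)=O)=CC[C@@H]45)[C@H](C(C)=O)C3
A7 | alternative 3 | metathesis precursor: C1 vinyl carbinol, C5–C13'H2–C11', 3-oxobut-1-en-2-yl on C11' | C=C1C(=O)O[C@@H]2C[C@H](C)[C@@](O)(C=C)[C@@H](C[C@H]12)C[C@]4(C(=C)C(C)=O)C(=O)O[C@H]5C[C@@H](C)C(CCC(C)=O)=CC[C@@H]45
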